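## Retrosynthetic overview

1. Target 9 ⇒ magnolol (6) + (1R,4R)-p-menth-2-en-1-ol (5). The aryl–C(sp3) bond ortho to one phenol is made last, by a new boronic-acid-templated dehydrative ortho-allylation that also sets the benzylic stereocentre trans to isopropyl.
2. 5 ⇒ (S)-p-menth-1-ene (2) by hydroxyselenation and selenoxide elimination (alkene transposition that leaves a tertiary allylic OH).
3. 2 ⇒ (S)-(−)-limonene (1) by chemoselective hydrogenation; the isopropyl-bearing stereocentre comes from the chiral pool.
4. No ring is formed in the route: the cyclohexene ring is that of limonene and both benzene rings are those of magnolol.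

Assumption: magnolol (6) and (S)-(−)-limonene (1, high ee) are bought; the cyclic boronates 7 and 8 of the catalytic step are counted as in-flask intermediates.

## Route

Step 1
Reactants: 1 (S)-(−)-limonene
Product: 2 (S)-p-menth-1-ene
Conditions: H2 (1 atm), RhCl(PPh3)3 (1 mol %), toluene, rt, stopped after 1.0 equiv H2
Reagents that add atoms: none
Why: Chemoselective homogeneous hydrogenation reduces the 1,1-disubstituted isopropenyl alkene and leaves the trisubstituted ring alkene alone; the C4 stereocentre is not touched.

Step 2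
Reactants: 2 (S)-p-menth-1-ene
Product: 3 (1R,2R,4S)-1-methyl-2-(phenylselanyl)-4-(propan-2-yl)cyclohexan-1-ol
Conditions: N-(phenylselanyl)phthalimide (1.2 equiv), H2O (3 equiv), camphorsulfonic acid (5 mol %), CH2Cl2, rt
Reagents that add atoms: N-(phenylselanyl)phthalimide (O=C1N([Se]c2ccccc2)C(=O)c2ccccc12); water (O)
Why: Hydroxyselenation (anti addition): water opens the seleniranium ion at the tertiary carbon (Markovnikov) in a trans-diaxial sense, giving OH on C1 (cis to isopropyl) and PhSe on C2 (trans to OH); both new centres are erased later (C2 becomes sp2 in step 3, C1 ionises in step 4), so minor diastereomers do no harm.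

Step 3
Reactants: 3 (1R,2R,4S)-1-methyl-2-(phenylselanyl)-4-(propan-2-yl)cyclohexan-1-ol
Product: 5 (1R,4R)-p-menth-2-en-1-ol, via selenoxide 4 (not isolated)
Conditions: 30% aq. H2O2 (2.5 equiv), pyridine (2 equiv), THF, 0 °C to rt
Reagents that add atoms: none
Why: Selenide oxidation and selenoxide syn-elimination: C1 carries no hydrogen, so elimination can only run towards C3 and gives the transposed tertiary allylic alcohol; C4 is untouched.

Step 4
Reactants: 5 (1R,4R)-p-menth-2-en-1-ol; 6 magnolol (2.0 equiv, excess recovered)
Product: 9 piperitylmagnolol (the target), via magnolol boronate 7 (not isolated), via product boronate 8 (not isolated)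
Conditions: C6F5B(OH)2 (20 mol %), 4 Å molecular sieves, CH2Cl2, 0 °C to rt; aq. NaHCO3 work-up
Reagents that add atoms: none
Why: Proposed new method: a boronic-acid-templated dehydrative Friedel–Crafts ortho-allylation in which C6F5B(OH)2 condenses with the 2,2'-biphenol to the seven-membered dioxaborepine 7, whose Lewis-acidic boron binds and ionises the tertiary allylic alcohol 5 to a contact ion pair (hydroxyborate and p-menthenyl allyl cation); the ring carbon C3 (the only free position ortho or para to oxygen, the para position carrying allyl) attacks the secondary allyl terminus anti to the neighbouring isopropyl group, which sets the new stereocentre R and trans to isopropyl, loss of water gives 8, and boron returns to unhindered magnolol because the new terpenyl group flanks the boron site, which with the excess of 6 should hold the reaction at mono-alkylation, while the weak acid leaves the allyl groups alone, cannot reprotonate dienes (no racemisation at C4) and keeps the phenol oxygens masked against cycloetherification; the closest known reaction types are arylboronic-acid-catalysed dehydrative Friedel–Crafts allylation with allylic alcohols and the acid-mediated terpenylation of resorcinols used for cannabidiol.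

## Compound list

1 | (S)-(−)-limonene, (4S)-1-methyl-4-(prop-1-en-2-yl)cyclohex-1-ene | CC1=CC[C@@H](C(C)=C)CC1 | starting material
2 | (S)-p-menth-1-ene, (4S)-1-methyl-4-(propan-2-yl)cyclohex-1-ene | CC1=CC[C@@H](C(C)C)CC1 | intermediate
3 | (1R,2R,4S)-1-methyl-2-(phenylselanyl)-4-(propan-2-yl)cyclohexan-1-ol (OH cis to isopropyl, PhSe trans to OH) | C[C@]1(O)[C@H]([Se]c2ccccc2)C[C@@H](C(C)C)CC1 | intermediate
4 | Se-oxide of 3 (selenoxide, both configurations at selenium) | C[C@]1(O)[C@H]([Se](=O)c2ccccc2)C[C@@H](C(C)C)CC1 | intermediate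
5 | (1R,4R)-1-methyl-4-(propan-2-yl)cyclohex-2-en-1-ol, (1R,4R)-p-menth-2-en-1-ol (OH and isopropyl on the same face) | C[C@]1(O)C=C[C@@H](C(C)C)CC1 | intermediate
6 | magnolol, 5,5'-di(prop-2-en-1-yl)-[1,1'-biphenyl]-2,2'-diol | C=CCc1ccc(O)c(-c2cc(CC=C)ccc2O)c1 | starting material
7 | 2,10-diallyl-6-(pentafluorophenyl)dibenzo[d,f][1,3,2]dioxaborepine (cyclic C6F5-boronate of magnolol) | C=CCc1ccc2OB(c3c(F)c(F)c(F)c(F)c3F)Oc3ccc(CC=C)cc3-c2c1 | intermediate
8 | 2,10-diallyl-4-[(1R,6R)-3-methyl-6-(propan-2-yl)cyclohex-2-en-1-yl]-6-(pentafluorophenyl)dibenzo[d,f][1,3,2]dioxaborepine (cyclic C6F5-boronate of 9) | C=CCc1cc([C@H]4C=C(C)CC[C@@H]4C(C)C)c2OB(c3c(F)c(F)c(F)c(F)c3F)Oc3ccc(CC=C)cc3-c2c1 | intermediate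
9 | 3-[(1R,6R)-3-methyl-6-(propan-2-yl)cyclohex-2-en-1-yl]-5,5'-di(prop-2-en-1-yl)-[1,1'-biphenyl]-2,2'-diol (aryl and isopropyl trans) | C=CCc1ccc(O)c(-c2cc(CC=C)cc([C@H]3C=C(C)CC[C@@H]3C(C)C)c2O)c1 | target

## Summary

Total step count: 4. Longest linear sequence: 4 steps (1 → 2 → 3 → 5 → 9).

Steps most likely to fail:

Step 4 (the proposed new method). The boronate may ionise 5 too slowly, bis-alkylation at C3' may compete, or 5 may dehydrate to dienes. The fallback uses known chemistry, sets out from 6 (with 5) and comes back at 9. Magnolol 6 is mono-acylated with pivaloyl chloride (1.0 equiv, Et3N, cat. DMAP, CH2Cl2, −20 °C), the first phenol of a 2,2'-biphenol being far more acidic than the second, to give 5,5'-diallyl-2'-hydroxy-[1,1'-biphenyl]-2-yl pivalate F1. F1 and 5 are then joined under the classical acid-mediated terpenylation conditions used for cannabidiol (BF3·OEt2 on Al2O3 or cat. TsOH, CH2Cl2, 0 °C). Only the free-phenol ring is activated, so alkylation goes ortho to its hydroxyl and anti to isopropyl, giving the terpenylated mono-pivalate F2. LiOH in THF/MeOH/H2O then removes the ester to give 9.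

Step 2. Hydroxyselenation of the trisubstituted alkene may stall or give the regioisomer with selenium on C1. The fallback sets out from 2 and comes back at 3. NBS in aqueous acetone at 0 °C gives the trans-diaxial bromohydrin (1R,2R,4S)-2-bromo-1-methyl-4-(propan-2-yl)cyclohexan-1-ol F3. NaOEt (1.1 equiv) in EtOH at 0 °C first closes it to (1R,2S,4S)-1,2-epoxy-p-menthane F4. PhSeH (1.2 equiv) is then added to the same flask and the mixture is heated to reflux; the small excess of ethoxide keeps a catalytic amount of selenolate present, which opens the epoxide at the secondary carbon C2 in a trans-diaxial sense to give 3.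

Step 3. The tertiary allylic alcohol is volatile and acid-sensitive, and excess peroxide with selenium residues can epoxidise it. The fallback sets out from 2 and comes back at 5, bypassing 3. A Schenck ene reaction of 2 with singlet oxygen (O2, visible light, cat. 5,10,15,20-tetraphenylporphyrin, CH2Cl2, 0 °C) gives the tertiary allylic hydroperoxides (1R,4R)-1-hydroperoxy-p-menth-2-ene F5 and (1S,4R)-1-hydroperoxy-p-menth-2-ene F6, beside secondary regioisomers. Reduction with PPh3 and chromatography of the tertiary alcohols gives 5 together with its C1 epimer (1S,4R)-p-menth-2-en-1-ol F7. F7 need not be removed, because ionisation in step 4 erases C1.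

## Further compounds

F1 | step 4 | magnolol mono-pivalate, 5,5'-diallyl-2'-hydroxy-[1,1'-biphenyl]-2-yl 2,2-dimethylpropanoate | C=CCc1ccc(O)c(-c2cc(CC=C)ccc2OC(=O)C(C)(C)C)c1
F2 | step 4 | 5,5'-diallyl-2'-hydroxy-3'-[(1R,6R)-3-methyl-6-(propan-2-yl)cyclohex-2-en-1-yl]-[1,1'-biphenyl]-2-yl 2,2-dimethylpropanoate | C=CCc1ccc(OC(=O)C(C)(C)C)c(-c2cc(CC=C)cc([C@H]3C=C(C)CC[C@@H]3C(C)C)c2O)c1
F3 | step 2 | (1R,2R,4S)-2-bromo-1-methyl-4-(propan-2-yl)cyclohexan-1-ol | C[C@]1(O)[C@H](Br)C[C@@H](C(C)C)CC1
F4 | step 2 | (1R,2S,4S)-1,2-epoxy-p-menthane (epoxide oxygen cis to isopropyl) | C[C@]12O[C@H]1C[C@@H](C(C)C)CC2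
F5 | step 3 | (1R,4R)-1-hydroperoxy-p-menth-2-ene | C[C@]1(OO)C=C[C@@H](C(C)C)CC1
F6 | step 3 | (1S,4R)-1-hydroperoxy-p-menth-2-ene | C[C@@]1(OO)C=C[C@@H](C(C)C)CC1
F7 | step 3 | (1S,4R)-p-menth-2-en-1-ol | C[C@@]1(O)C=C[C@@H](C(C)C)CC1
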